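## Structural features

The target is a germacranolide: a ten-membered carbocycle (C1–C10) fused trans at C7–C8 to an α-methylene-γ-butyrolactone (C7–C11(=C13)–C12(=O)–O–C8). The carbocycle holds one E-trisubstituted alkene (C1=C10, methyl on C10) and one cis trisubstituted epoxide (C4–C5, methyl on C4, with C3 and C6 on the same face of the oxirane). Secondary acetates sit at C2 (allylic to C1=C10) and at C6 (between the epoxide and the lactone carbon C7). Five of the six stereocentres are contiguous (4R,5S,6S,7R,8S). The sixth, C2 (S), is separated from them by the C3 methylene on one side and by the sp2 atoms C1 and C10 on the other. The fragile groups are the Michael-accepting methylene lactone, the two esters, and the epoxide, which is acid-labile, has a neighbouring acetate that can participate, and lies β,γ to C2, so that a carbonyl at C2 invites base-induced opening. The real difficulty is to close the strained medium ring with all of this in place and to control the remote C2 centre. The key step uses the fact that C2 is a carbinol bonded directly to the alkene carbon C1: the C1–C2 bond can be made last, from an E-alkenyl iodide at C1 and an aldehyde at C2, without touching the C4–C8 array.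

## Logic of the disconnections

28 is cut at the ester C–O bond on C2. This leaves 27, in which the only free hydroxyl is the one to be acylated, so the last step needs no selectivity.

27 is cut at C1–C2, which opens the ten-membered ring to 25. The cut removes the ring and the C2 stereocentre in one move and leaves every other centre in place. The forward step must add an alkenyl metal to an aldehyde in the presence of an epoxide, two esters and a methylene lactone, must favour ring closure over oligomerisation, and must set C2 by catalyst control. Three design points follow: the chromium alkoxide 26 is handed to zirconium so that chromium turns over, the chiral chromium complex is preformed with less base than ligand so that no free base meets 25, and the C6 acetate is already in place so that only one acylation follows.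

25 is traced back through 24 and 23 to 22 by functional-group changes only: aldehyde from primary alcohol, primary alcohol from its oxidatively removable benzyl-type ether, acetate from the C6 alcohol. The aldehyde is unmasked last because it is β,γ to the epoxide. The forward steps must be free of strong acid and of amine bases once the aldehyde exists.

22 is cut at C6–C7 into 9 and 21. This is the convergent cut: it separates the epoxide fragment from the lactone fragment and creates C6 and C7 together, with the exocyclic methylene arising by allylic transposition. The forward Barbier-type allylation must deliver trans C7/C8, the anti relation of O6 and C8, and the Felkin sense at the epoxy aldehyde. All three preferences point to the same isomer.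

21 is cut at the C7=C11 ring alkene, giving 20, and then at the ester C–O bond, giving 18 and 19. The bromine enters with 19. This avoids a late allylic bromination of a methylbutenolide, which would have to tell the methyl group from the doubly activated C8–H and from the allylic positions of the iodoalkene chain. The forward ring closure must tolerate an allylic bromide and a hindered iodoalkene.

18 is cut at C10–CH3 and C1–I (syn methylmetalation of an alkyne, then iodination), giving 16. 16 is cut at the vinyl carbon added by one-carbon homologation and at the silyl group, giving 13 through 14 and 15. 13 is cut at the C9–alkyne bond, giving 10 and 11 through 12. C8 therefore comes from the chiral pool and is never touched.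

9 is traced back through 8 (oxidation level), 7 (the two epoxide C–O bonds, set by reagent-controlled epoxidation of a Z-allylic alcohol), 6 (reduction), 4 (the C4–CH3 bond, made by syn conjugate addition, which fixes the Z geometry through 5), 2 (the C5–C6 bond, by carboxylation of the acetylide 3) and 1. The forward sequence must keep the Z geometry, since it becomes the cis-epoxide.

## Other disconnections considered

Alternative 1: The cut is at C6–C7, with the ring enlarged in the retrosynthetic sense to the thirteen-membered cyclic diallyl ether A1, in which oxygen links C6 to C13. In the forward direction n-BuLi removes a proton at the ether carbon C6 and a [2,3]-sigmatropic shift contracts the ring to the ten-membered dienol A2. This forms C6–C7, the C6 hydroxyl and the C11=C13 methylene together.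
- In its favour: the ring is first closed as an unstrained large-ring ether, and the contraction is concerted and sets two adjacent centres (C6, C7) with the ring. On the number of stereocentres set in the ring-forming step it is better than the chosen plan (two against one), and on ease of ring closure it is at least its equal.
- Against it here: the strongly basic conditions exclude the epoxide, the esters and the lactone, so all of them come afterwards. Both ether α-carbons (C6 and C13) are allylic and either can be deprotonated, and a [1,2]-shift can compete. The C6/C7 relation would depend on the folding of the macrocycle and not on a simple acyclic rule. After A2, C12 must be oxidised and lactonised onto O8, C4=C5 epoxidised chemo- and face-selectively beside C1=C10, three silyl ethers told apart and two acetates installed, which is at least six further steps against one.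
- Comparison: on structure it handles the C6/C7 pair more directly than the chosen plan but leaves the oxidation pattern unfinished. On mechanism it is pericyclic and stereospecific but anionic, whereas the chosen closure is neutral and ligand-controlled. On step economy the chosen plan is shorter after the key step and convergent before it.

Alternative 2: The cut is at C8–C9, with retro ring expansion to the divinylcyclohexenol A3. In the forward direction KH with 18-crown-6 forms the tertiary C6 alkoxide and a chair [3,3]-shift breaks the C1–C6 ring bond, forms C8–C9 and gives the ten-membered dienone A4.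
- In its favour: there is no macrocyclisation. The ten-membered ring grows out of a six-membered ring without dilution, the chair fixes E-C1=C10, the cyclohexene supplies Z-C4=C5, and chirality is relayed to C8. On the reliability of medium-ring formation this is better than the chosen plan.
- Against it here: A4 is a bare dienone. C7 has no carbon substituent, C6 is a ketone and C8 carries silicon. The lactone carbons, the C6 centre, the C8 oxygen, the epoxide and both acetates would all have to be added on a flexible ring, where the facial control of enolate alkylation at C7 and of reduction at C6 is uncertain and transannular reactions are a threat. Converting the arylsilane into a hydroxyl needs electrophilic activation that also attacks trisubstituted alkenes. At least eight steps would follow.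
- Comparison: on structure it solves the ring and one alkene geometry elegantly but none of the C4–C7 array, which the chosen plan brings in finished. On mechanism it is a predictable sigmatropic shift but under strongly basic conditions. On step economy the chosen plan is clearly shorter after the key step.

Alternative 3: Both ring alkenes are cut (C1=C10 and C4=C5), leading back to the cis-anti-cis 6-4-4 tricycle A5, which would come from a [2+2] photocycloaddition of two small-ring partners. In the forward direction, heating A5 cleaves the central cyclobutane across C5–C10 and C1–C4 and gives the dienone A6.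
- In its favour: it is the shortest assembly of the carbocycle. Two steps give the ten-membered ring with both trisubstituted alkenes, the C7 acetic ester arm and the C2 and C8 oxygens, with no dilution. C4=C5 emerges as part of an enone, a handle for chemoselective nucleophilic epoxidation. On skeletal step count it is better than the chosen plan, and on differentiating the two alkenes it is its equal.
- Against it here: the photocycloaddition must be regio- and face-selective with two substituted partners, one of them an enantiopure oxygenated cyclobutene that is not readily available. The thermolysis needs about 200 °C, where it is not obvious which alkene becomes E, where 1,5-dienes of this kind can undergo Cope rearrangement to divinylcyclohexanes, and where the β-silyloxy ketone can eliminate. After A6 there remain C6 reduction with facial control, epoxidation, lactonisation, α-methylenation, desilylation and two acetylations, at least six steps.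
- Comparison: on structure it builds the ring fastest but leaves C4, C5 and C6 to late substrate control, whereas the chosen plan sets them early by reagent control. On mechanism it depends on a high-temperature fragmentation with competing pericyclic paths, against a room-temperature catalytic addition. On step economy it wins up to the ring and loses after it.

Key step: step 16

Assumptions and remarks on the chemistry:
- Germacrane numbering is used throughout (C1–C10 ring, C11–C13 lactone carbons).
- The configurations of 25 and 27 agree with 28 at every shared centre (E-alkene, cis-epoxide, trans-lactone; 4R,5S,6S,7R,8S, and 2S in 27), so no correction is needed.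
- The oxazoline sulfonamide ligand in step 16 is used as the antipode that gives Re-face addition at the C2 aldehyde (2S). Which antipode this is would be settled on a simple model aldehyde before 25 is committed; both derive from commercial (S)- and (R)-tert-leucinol.

## Steps

Step 1
Reactants: 1 but-3-yn-1-ol
Product: 2 1-[(but-3-yn-1-yloxy)methyl]-4-methoxybenzene
Conditions: NaH, 4-methoxybenzyl chloride, Bu4NI (cat.), THF/DMF, 0 °C to rt
Reagents that add atoms: 4-methoxybenzyl chloride, COc1ccc(CCl)cc1
Why: Williamson etherification of the alkoxide; the alkyne C–H is not deprotonated by NaH under these conditions. The 4-methoxybenzyl ether is chosen because it can be removed at the end by neutral oxidation.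

Step 2
Reactants: 2 1-[(but-3-yn-1-yloxy)methyl]-4-methoxybenzene
Product: 4 methyl 5-[(4-methoxybenzyl)oxy]pent-2-ynoate, via lithium acetylide 3 (not isolated)
Conditions: n-BuLi, THF, −78 °C; ClCO2Me, −78 to 0 °C
Reagents that add atoms: methyl chloroformate, COC(=O)Cl
Why: Deprotonation of the terminal alkyne and C-acylation of the acetylide 3 by the chloroformate, the standard ynoate synthesis; it forms the C5–C6 bond.

Step 3
Reactants: 4 methyl 5-[(4-methoxybenzyl)oxy]pent-2-ynoate
Product: 6 methyl (2Z)-5-[(4-methoxybenzyl)oxy]-3-methylpent-2-enoate, via alkenylcuprate 5 (not isolated)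
Conditions: Me2CuLi (from CuI and MeLi), THF, −78 °C; MeOH quench at −78 °C
Reagents that add atoms: lithium dimethylcuprate, [Li+].C[Cu-]C
Why: syn-Carbocupration of the ynoate places the new methyl and copper cis, so protonation of 5 with retention gives the Z-enoate with C3 and C6 cis, the geometry that becomes the cis-epoxide. The cold quench prevents equilibration through the allenolate.

Step 4
Reactants: 6 methyl (2Z)-5-[(4-methoxybenzyl)oxy]-3-methylpent-2-enoate
Product: 7 (2Z)-5-[(4-methoxybenzyl)oxy]-3-methylpent-2-en-1-ol
Conditions: i-Bu2AlH, CH2Cl2, −78 to 0 °C; aq. potassium sodium tartrate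
Reagents that add atoms: none
Why: 1,2-Reduction of the enoate to the allylic alcohol by the aluminium hydride; the alkene geometry and the benzyl ether are not affected.

Step 5
Reactants: 7 (2Z)-5-[(4-methoxybenzyl)oxy]-3-methylpent-2-en-1-ol
Product: 8 [(2S,3R)-3-{2-[(4-methoxybenzyl)oxy]ethyl}-3-methyloxiran-2-yl]methanol
Conditions: Ti(OiPr)4 (10 mol %), L-(+)-diethyl tartrate (12 mol %), t-BuOOH, 4 Å MS, CH2Cl2, −20 °C
Reagents that add atoms: tert-butyl hydroperoxide, CC(C)(C)OO
Why: Sharpless asymmetric epoxidation; with L-(+)-tartrate a 3,3-disubstituted Z-allylic alcohol of the nerol type is epoxidised on the face that gives (2S,3R), that is C5 S and C4 R. Oxygen transfer is syn, so C3 and C6 stay cis.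

Step 6
Reactants: 8 [(2S,3R)-3-{2-[(4-methoxybenzyl)oxy]ethyl}-3-methyloxiran-2-yl]methanol
Product: 9 (2R,3R)-3-{2-[(4-methoxybenzyl)oxy]ethyl}-3-methyloxirane-2-carbaldehyde
Conditions: Dess–Martin periodinane, NaHCO3, CH2Cl2, 0 °C to rt
Reagents that add atoms: none
Why: Dess–Martin oxidation under buffered conditions; α,β-epoxy aldehydes of this kind keep their configuration and are used without storage. The descriptor at the aldehyde-bearing carbon changes from S to R only because the CIP priorities change.

Step 7
Reactants: 10 (S)-2-(chloromethyl)oxirane; 11 ethynyltrimethylsilane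
Product: 13 (2S)-1-chloro-5-(trimethylsilyl)pent-4-yn-2-ol, via lithium silylacetylide 12 (not isolated)
Conditions: n-BuLi, THF, −78 °C; BF3·OEt2; then 10, −78 °C
Reagents that add atoms: none
Why: BF3-promoted opening of the epoxide at its unsubstituted carbon by the acetylide 12 (Yamaguchi-type alkynylation); the stereocentre of 10 is not touched and becomes C8. Chloride is kept as the leaving group for the next step.

Step 8
Reactants: 13 (2S)-1-chloro-5-(trimethylsilyl)pent-4-yn-2-ol
Product: 16 (3S)-hex-1-en-5-yn-3-ol, via silyl epoxide 14 (not isolated), via silylated enynol 15 (not isolated)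
Conditions: Me3S+ I− (3.5 equiv), n-BuLi (3.3 equiv), THF, −20 °C to rt; then MeOH, K2CO3, rt
Reagents that add atoms: trimethylsulfonium iodide, C[S+](C)C.[I-]
Why: Excess dimethylsulfonium methylide (the Corey–Chaykovsky reagent) closes the chlorohydrin to epoxide 14, opens it at CH2, and the β-oxido sulfonium loses dimethyl sulfide to give the vinyl carbinol 15, a known one-carbon homologation that leaves the carbinol centre untouched. Methanolic carbonate then cleaves the alkynyl C–Si bond; 16 is volatile and is carried on as a solution.

Step 9
Reactants: 16 (3S)-hex-1-en-5-yn-3-ol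
Product: 18 (3S,5E)-6-iodo-5-methylhexa-1,5-dien-3-ol, via alkenylalane 17 (not isolated)
Conditions: Me3Al (3 equiv), Cp2ZrCl2 (25 mol %), CH2Cl2, 0 °C to rt; then I2, THF, −30 to 0 °C
Reagents that add atoms: trimethylaluminium, C[Al](C)C; iodine, II
Why: Negishi zirconium-catalysed carboalumination adds methyl and aluminium syn, with aluminium at the terminal carbon, to the alkyne, which reacts much faster than the monosubstituted alkene. Iodinolysis of 17 with retention gives the E-iodoalkene.

Step 10
Reactants: 18 (3S,5E)-6-iodo-5-methylhexa-1,5-dien-3-ol; 19 2-(bromomethyl)prop-2-enoic acid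
Product: 20 (3S,5E)-6-iodo-5-methylhexa-1,5-dien-3-yl 2-(bromomethyl)prop-2-enoate
Conditions: DCC, DMAP (5 mol %), CH2Cl2, 0 °C
Reagents that add atoms: none
Why: Steglich esterification of the secondary alcohol with retention at C8; low temperature and a small amount of DMAP limit attack on the allylic bromide.

Step 11
Reactants: 20 (3S,5E)-6-iodo-5-methylhexa-1,5-dien-3-yl 2-(bromomethyl)prop-2-enoate
Product: 21 (5S)-3-(bromomethyl)-5-[(2E)-3-iodo-2-methylprop-2-en-1-yl]furan-2(5H)-one
Conditions: second-generation Grubbs catalyst (5 mol %), CH2Cl2 (5 mM), 40 °C
Reagents that add atoms: none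
Why: Ring-closing metathesis of an allylic ester of a 2-substituted acrylic acid to a butenolide, known for such acrylates. The catalyst loads at the monosubstituted vinyl group and closes onto the 1,1-disubstituted acrylate with loss of ethene; the trisubstituted iodoalkene is too hindered to take part.

Step 12
Reactants: 9 (2R,3R)-3-{2-[(4-methoxybenzyl)oxy]ethyl}-3-methyloxirane-2-carbaldehyde; 21 (5S)-3-(bromomethyl)-5-[(2E)-3-iodo-2-methylprop-2-en-1-yl]furan-2(5H)-one
Product: 22 (4S,5S)-4-[(S)-hydroxy{(2S,3R)-3-{2-[(4-methoxybenzyl)oxy]ethyl}-3-methyloxiran-2-yl}methyl]-5-[(2E)-3-iodo-2-methylprop-2-en-1-yl]-3-methylideneoxolan-2-one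
Conditions: In powder (2 equiv), THF/H2O (1:1), rt
Reagents that add atoms: none
Why: Barbier-type indium allylation: the allylindium from 21 reacts at its γ-carbon C7 through a closed chair transition state, forming C6–C7 and moving the double bond to the exocyclic position. Attack is on the butenolide face opposite the C8 side chain (trans C7/C8), and the ring-fixed E-type allyl geometry gives the anti relation of O6 and C8. This sense coincides with Felkin–Anh addition to the epoxy aldehyde (epoxide C–O anti to the nucleophile), so the three elements are matched.

Step 13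
Reactants: 22 (4S,5S)-4-[(S)-hydroxy{(2S,3R)-3-{2-[(4-methoxybenzyl)oxy]ethyl}-3-methyloxiran-2-yl}methyl]-5-[(2E)-3-iodo-2-methylprop-2-en-1-yl]-3-methylideneoxolan-2-one
Product: 23 (S)-{(2S,3R)-3-{2-[(4-methoxybenzyl)oxy]ethyl}-3-methyloxiran-2-yl}{(2S,3R)-2-[(2E)-3-iodo-2-methylprop-2-en-1-yl]-4-methylidene-5-oxooxolan-3-yl}methyl acetate
Conditions: Ac2O, pyridine, DMAP (cat.), CH2Cl2, 0 °C
Reagents that add atoms: acetic anhydride, CC(=O)OC(C)=O
Why: Nucleophile-catalysed acylation of the secondary alcohol; it installs the C6 acetate of the target and removes the hydroxyl that could otherwise translactonise from O8 to O6.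

Step 14
Reactants: 23 (S)-{(2S,3R)-3-{2-[(4-methoxybenzyl)oxy]ethyl}-3-methyloxiran-2-yl}{(2S,3R)-2-[(2E)-3-iodo-2-methylprop-2-en-1-yl]-4-methylidene-5-oxooxolan-3-yl}methyl acetate
Product: 24 (S)-[(2S,3R)-3-(2-hydroxyethyl)-3-methyloxiran-2-yl]{(2S,3R)-2-[(2E)-3-iodo-2-methylprop-2-en-1-yl]-4-methylidene-5-oxooxolan-3-yl}methyl acetate
Conditions: DDQ, CH2Cl2/pH 7 phosphate buffer (10:1), 0 °C to rt
Reagents that add atoms: none
Why: Oxidative cleavage of the 4-methoxybenzyl ether (hydride abstraction by DDQ, then hydrolysis of the oxocarbenium ion) under buffered neutral conditions that leave the epoxide, acetate, enoate and iodoalkene intact.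

Step 15
Reactants: 24 (S)-[(2S,3R)-3-(2-hydroxyethyl)-3-methyloxiran-2-yl]{(2S,3R)-2-[(2E)-3-iodo-2-methylprop-2-en-1-yl]-4-methylidene-5-oxooxolan-3-yl}methyl acetate
Product: 25 (S)-[(2S,3R)-3-methyl-3-(2-oxoethyl)oxiran-2-yl]{(2S,3R)-2-[(2E)-3-iodo-2-methylprop-2-en-1-yl]-4-methylidene-5-oxooxolan-3-yl}methyl acetate
Conditions: Dess–Martin periodinane, NaHCO3 (solid), CH2Cl2, 0 °C to rt; filtration through deactivated silica, used at once
Reagents that add atoms: none
Why: Dess–Martin oxidation needs no amine base, which matters because the β,γ-epoxy aldehyde can open its epoxide by β-elimination. The aldehyde is not stored and goes directly into step 16.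

Step 16
Reactants: 25 (S)-[(2S,3R)-3-methyl-3-(2-oxoethyl)oxiran-2-yl]{(2S,3R)-2-[(2E)-3-iodo-2-methylprop-2-en-1-yl]-4-methylidene-5-oxooxolan-3-yl}methyl acetate
Product: 27 (1(10)E,2S,4R,5S,6S,7R,8S)-6-acetoxy-4,5-epoxy-2-hydroxygermacra-1(10),11(13)-dien-12,8-olide, via zirconium alkoxide 26 (not isolated)
Conditions: CrCl3(THF)3 (20 mol %), tert-leucinol-derived oxazoline sulfonamide ligand (24 mol %), 1,8-bis(dimethylamino)naphthalene (22 mol %), NiCl2(2,9-dimethyl-1,10-phenanthroline) (3 mol %), Cp2ZrCl2 (1.2 equiv), LiCl, MeCN, Al anode, Ni-foam cathode, constant current, slow addition of 25 (final 2 mM), rt; aq. potassium sodium tartrate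
Reagents that add atoms: none
Why: Zerovalent nickel, formed from NiCl2 by divalent chromium, inserts into the C1–I bond and passes the alkenyl group with retention of the E geometry to trivalent chromium, which adds it to the C2 aldehyde; Cp2ZrCl2 takes over the alkoxide as 26 and the released trivalent chromium is reduced at the cathode back to the divalent state, while the aluminium anode is consumed. The closest known reactions are the Nozaki–Hiyama–Kishi ring closure of iodoalkenyl aldehydes with stoichiometric chromium and the ligand-controlled, chromium-catalytic coupling of alkenyl iodides with aldehydes under chemical or electrode turnover; the step applies the catalytic, electrode-driven form to a ring closure. The ten-membered carbocycle closes by 10-exo-trig attack of C1 on the C2 carbonyl carbon. The new centre C2 (S) is set by the chiral sulfonamide ligand on chromium, which directs the alkenyl group to the Re face of the aldehyde; the turn imposed by the trans-lactone and the cis-epoxide is only a secondary influence because C2 is remote from the other centres. Chemoselectivity for the aldehyde over the acetate, the lactone and the enoate rests on the low basicity and aldehyde preference of alkenylchromium species. Ring closure is favoured over oligomerisation by slow addition at low concentration. The epoxide is protected by the absence of free base (less base than ligand, complex preformed) and by the mildness of the zirconium and chromium Lewis acids in acetonitrile. The low nickel loading limits conjugate addition of the alkenylnickel to the methylene lactone.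

Step 17
Reactants: 27 (1(10)E,2S,4R,5S,6S,7R,8S)-6-acetoxy-4,5-epoxy-2-hydroxygermacra-1(10),11(13)-dien-12,8-olide
Product: 28 (1(10)E,2S,4R,5S,6S,7R,8S)-2,6-diacetoxy-4,5-epoxygermacra-1(10),11(13)-dien-12,8-olide
Conditions: Ac2O, pyridine, DMAP (cat.), CH2Cl2, 0 °C
Reagents that add atoms: acetic anhydride, CC(=O)OC(C)=O
Why: Standard acetylation of the only free hydroxyl, the secondary allylic alcohol at C2; no stereocentre is involved.

## Compound list

1 | but-3-yn-1-ol | C#CCCO | starting material
2 | 1-[(but-3-yn-1-yloxy)methyl]-4-methoxybenzene | C#CCCOCc1ccc(OC)cc1 | intermediate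
3 | {4-[(4-methoxybenzyl)oxy]but-1-yn-1-yl}lithium (not isolated) | [Li]C#CCCOCc1ccc(OC)cc1 | intermediate
4 | methyl 5-[(4-methoxybenzyl)oxy]pent-2-ynoate | COC(=O)C#CCCOCc1ccc(OC)cc1 | intermediate
5 | lithium methyl{1-(methoxycarbonyl)-4-[(4-methoxybenzyl)oxy]-2-methylbut-1-en-1-yl}cuprate, copper cis to the 2-methyl group (not isolated) | COC(=O)/C([Cu-]C)=C(/C)CCOCc1ccc(OC)cc1.[Li+] | intermediate
6 | methyl (2Z)-5-[(4-methoxybenzyl)oxy]-3-methylpent-2-enoate | COC(=O)/C=C(/C)CCOCc1ccc(OC)cc1 | intermediate
7 | (2Z)-5-[(4-methoxybenzyl)oxy]-3-methylpent-2-en-1-ol | OC/C=C(/C)CCOCc1ccc(OC)cc1 | intermediate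
8 | [(2S,3R)-3-{2-[(4-methoxybenzyl)oxy]ethyl}-3-methyloxiran-2-yl]methanol | OC[C@@H]1O[C@]1(C)CCOCc2ccc(OC)cc2 | intermediate
9 | (2R,3R)-3-{2-[(4-methoxybenzyl)oxy]ethyl}-3-methyloxirane-2-carbaldehyde | O=C[C@@H]1O[C@]1(C)CCOCc2ccc(OC)cc2 | intermediate
10 | (S)-2-(chloromethyl)oxirane | ClC[C@@H]1CO1 | starting material
11 | ethynyltrimethylsilane | C#C[Si](C)(C)C | starting material
12 | lithium (trimethylsilyl)acetylide (not isolated) | [Li]C#C[Si](C)(C)C | intermediate
13 | (2S)-1-chloro-5-(trimethylsilyl)pent-4-yn-2-ol | ClC[C@@H](O)CC#C[Si](C)(C)C | intermediate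
14 | trimethyl{3-[(2S)-oxiran-2-yl]prop-1-yn-1-yl}silane (not isolated) | C[Si](C)(C)C#CC[C@H]1CO1 | intermediate
15 | (3S)-6-(trimethylsilyl)hex-1-en-5-yn-3-ol (not isolated) | O[C@@H](CC#C[Si](C)(C)C)C=C | intermediate
16 | (3S)-hex-1-en-5-yn-3-ol | O[C@@H](CC#C)C=C | intermediate
17 | dimethylaluminium alkoxide of (3S,5E)-6-(dimethylalumanyl)-5-methylhexa-1,5-dien-3-ol (not isolated) | C[Al](C)O[C@@H](C/C(C)=C/[Al](C)C)C=C | intermediate
18 | (3S,5E)-6-iodo-5-methylhexa-1,5-dien-3-ol | O[C@@H](C/C(C)=C/I)C=C | intermediate
19 | 2-(bromomethyl)prop-2-enoic acid | OC(=O)C(=C)CBr | starting material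
20 | (3S,5E)-6-iodo-5-methylhexa-1,5-dien-3-yl 2-(bromomethyl)prop-2-enoate | C=C(CBr)C(=O)O[C@@H](C/C(C)=C/I)C=C | intermediate
21 | (5S)-3-(bromomethyl)-5-[(2E)-3-iodo-2-methylprop-2-en-1-yl]furan-2(5H)-one | O=C1O[C@@H](C/C(C)=C/I)C=C1CBr | intermediate
22 | (4S,5S)-4-[(S)-hydroxy{(2S,3R)-3-{2-[(4-methoxybenzyl)oxy]ethyl}-3-methyloxiran-2-yl}methyl]-5-[(2E)-3-iodo-2-methylprop-2-en-1-yl]-3-methylideneoxolan-2-one | C=C1C(=O)O[C@@H](C/C(C)=C/I)[C@@H]1[C@H](O)[C@@H]2O[C@]2(C)CCOCc3ccc(OC)cc3 | intermediate
23 | (S)-{(2S,3R)-3-{2-[(4-methoxybenzyl)oxy]ethyl}-3-methyloxiran-2-yl}{(2S,3R)-2-[(2E)-3-iodo-2-methylprop-2-en-1-yl]-4-methylidene-5-oxooxolan-3-yl}methyl acetate | C=C1C(=O)O[C@@H](C/C(C)=C/I)[C@@H]1[C@H](OC(C)=O)[C@@H]2O[C@]2(C)CCOCc3ccc(OC)cc3 | intermediate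
24 | (S)-[(2S,3R)-3-(2-hydroxyethyl)-3-methyloxiran-2-yl]{(2S,3R)-2-[(2E)-3-iodo-2-methylprop-2-en-1-yl]-4-methylidene-5-oxooxolan-3-yl}methyl acetate | C=C1C(=O)O[C@@H](C/C(C)=C/I)[C@@H]1[C@H](OC(C)=O)[C@@H]2O[C@]2(C)CCO | intermediate
25 | (S)-[(2S,3R)-3-methyl-3-(2-oxoethyl)oxiran-2-yl]{(2S,3R)-2-[(2E)-3-iodo-2-methylprop-2-en-1-yl]-4-methylidene-5-oxooxolan-3-yl}methyl acetate | C=C1C(=O)O[C@@H](C/C(C)=C/I)[C@@H]1[C@H](OC(C)=O)[C@@H]2O[C@]2(C)CC=O | intermediate
26 | chlorobis(cyclopentadienyl)zirconium 2-alkoxide of 27 (not isolated) | C=C1C(=O)O[C@H]2C/C(C)=C/[C@@H](O[Zr](Cl)(C4C=CC=C4)C5C=CC=C5)C[C@@]3(C)O[C@H]3[C@@H](OC(C)=O)[C@H]12 | intermediate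
27 | (1(10)E,2S,4R,5S,6S,7R,8S)-6-acetoxy-4,5-epoxy-2-hydroxygermacra-1(10),11(13)-dien-12,8-olide | C=C1C(=O)O[C@H]2C/C(C)=C/[C@@H](O)C[C@@]3(C)O[C@H]3[C@@H](OC(C)=O)[C@H]12 | intermediate
28 | (1(10)E,2S,4R,5S,6S,7R,8S)-2,6-diacetoxy-4,5-epoxygermacra-1(10),11(13)-dien-12,8-olide | C=C1C(=O)O[C@H]2C/C(C)=C/[C@@H](OC(C)=O)C[C@@]3(C)O[C@H]3[C@@H](OC(C)=O)[C@H]12 | target

## Step count and least certain steps

Total: 17 steps. Longest linear sequence: 12 steps (steps 1–6, then 12–17); the other branch is steps 7–11, then 12–17.

Step 16 (key step). Three processes are the most likely failures. The first is loss of the substrate before ring closure: base- or Lewis-acid-induced opening of the epoxide β,γ to the aldehyde, possibly assisted by the neighbouring C6 acetate, in contact with aluminium and zirconium salts during the slow addition. The second is oligomerisation, because a strained ten-membered ring closes slowly. The third is erosion of ligand control at C2 if the conformational demands of the closing ring oppose the facial preference of the catalyst. The lability of 25 made in step 15 belongs to this risk, since 25 is made and used in one sequence. Fallback: it sets out from 25 and returns at 27. Ring closure with stoichiometric CrCl2 and catalytic NiCl2 in DMSO at high dilution, the long-established form of this macrocyclisation, would give 27 together with its C2 epimer, 2-epi-27 F1. Dess–Martin oxidation of the mixture would give the ten-membered enone F2. Reduction with the (R)-2-methyl-CBS-oxazaborolidine and catecholborane at −78 °C, in which the alkenyl group acts as the large substituent, should then deliver the 2S alcohol 27. Stereocontrol at C2 is thereby moved from the C–C bond formation to a reagent-controlled reduction.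

Step 12. The likely failure is incomplete facial selectivity at the aldehyde or a boat-like transition state, because three control elements must cooperate in water, where the Felkin preference of epoxy aldehydes is only moderate; this would give the C6 epimer. A lesser risk is opening of the epoxide by indium salts. Fallback: it sets out from 9 and 21 and returns at 23. The C6 epimer of 22, 6-epi-22 F3, would be separated and converted directly into 23 by Mitsunobu esterification with acetic acid (PPh3, diisopropyl azodicarboxylate, toluene, 0 °C), which inverts C6 and installs the acetate in one operation. The C6 configuration is thereby corrected at the C–O bond and not in the C–C bond formation.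

Step 11. The likely failure is slow ring closure onto the electron-poor 1,1-disubstituted acrylate, with catalyst decay caused by the allylic bromide and with competing dimerisation through the vinyl groups. Fallback: it sets out from 18 and returns at 21, with the bromide introduced after ring closure. Commercial ethyl 2-(hydroxymethyl)acrylate would be silylated (TBSCl, imidazole) to ethyl 2-{[tert-butyl(dimethyl)silyl]oxymethyl}prop-2-enoate F4 and saponified (LiOH, THF/H2O) to 2-{[tert-butyl(dimethyl)silyl]oxymethyl}prop-2-enoic acid F5. Esterification with 18 (DCC, DMAP) would give (3S,5E)-6-iodo-5-methylhexa-1,5-dien-3-yl 2-{[tert-butyl(dimethyl)silyl]oxymethyl}prop-2-enoate F6. Ring-closing metathesis would give (5S)-3-{[tert-butyl(dimethyl)silyl]oxymethyl}-5-[(2E)-3-iodo-2-methylprop-2-en-1-yl]furan-2(5H)-one F7, and Ph3PBr2 in CH2Cl2 would convert the silyl ether directly into the bromide 21.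

Step 9. The likely failure is competing carbometalation or hydrometalation of the monosubstituted alkene, or ionisation of the allylic aluminium alkoxide, during the methylalumination. Fallback: it sets out from 13 and returns at 18, with the alkene introduced after the iodoalkene. Methanolic K2CO3 would give (2S)-1-chloropent-4-yn-2-ol F8. Carboalumination and iodination as in step 9 would give (2S,4E)-1-chloro-5-iodo-4-methylpent-4-en-2-ol F9. Treatment with preformed dimethylsulfonium methylide, free of residual n-BuLi so that the iodoalkene is not exchanged, would then give 18.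

## Further compounds

F1 | step 16 | (1(10)E,2R,4R,5S,6S,7R,8S)-6-acetoxy-4,5-epoxy-2-hydroxygermacra-1(10),11(13)-dien-12,8-olide (2-epi-27) | C=C1C(=O)O[C@H]2C/C(C)=C/[C@H](O)C[C@@]3(C)O[C@H]3[C@@H](OC(C)=O)[C@H]12
F2 | step 16 | (1(10)E,4R,5S,6S,7R,8S)-6-acetoxy-4,5-epoxy-2-oxogermacra-1(10),11(13)-dien-12,8-olide | C=C1C(=O)O[C@H]2C/C(C)=C/C(=O)C[C@@]3(C)O[C@H]3[C@@H](OC(C)=O)[C@H]12
F3 | step 12 | 6-epi-22, (R)-configured carbinol carbon, otherwise as 22 | C=C1C(=O)O[C@@H](C/C(C)=C/I)[C@@H]1[C@@H](O)[C@@H]2O[C@]2(C)CCOCc3ccc(OC)cc3
F4 | step 11 | ethyl 2-{[tert-butyl(dimethyl)silyl]oxymethyl}prop-2-enoate | C=C(CO[Si](C)(C)C(C)(C)C)C(=O)OCC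
F5 | step 11 | 2-{[tert-butyl(dimethyl)silyl]oxymethyl}prop-2-enoic acid | C=C(CO[Si](C)(C)C(C)(C)C)C(=O)O
F6 | step 11 | (3S,5E)-6-iodo-5-methylhexa-1,5-dien-3-yl 2-{[tert-butyl(dimethyl)silyl]oxymethyl}prop-2-enoate | C=C(CO[Si](C)(C)C(C)(C)C)C(=O)O[C@@H](C/C(C)=C/I)C=C
F7 | step 11 | (5S)-3-{[tert-butyl(dimethyl)silyl]oxymethyl}-5-[(2E)-3-iodo-2-methylprop-2-en-1-yl]furan-2(5H)-one | O=C1O[C@@H](C/C(C)=C/I)C=C1CO[Si](C)(C)C(C)(C)C
F8 | step 9 | (2S)-1-chloropent-4-yn-2-ol | ClC[C@@H](O)CC#C
F9 | step 9 | (2S,4E)-1-chloro-5-iodo-4-methylpent-4-en-2-ol | ClC[C@@H](O)C/C(C)=C/I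
A1 | alternative 1 | thirteen-membered cyclic diallyl ether (O links C6 and C13; C8 trans to C13 across C7=C11; 1(10)E,4Z; 2S,8S; 2-OTBS, 8-OTES, CH2OTES on C11) | O1C/C(CO[Si](CC)(CC)CC)=C/[C@@H](O[Si](CC)(CC)CC)C/C(C)=C/[C@@H](O[Si](C)(C)C(C)(C)C)C/C(C)=C\C1
A2 | alternative 1 | (1(10)E,4Z)-2-(tert-butyldimethylsilyloxy)-8-(triethylsilyloxy)-7-[3-(triethylsilyloxy)prop-1-en-2-yl]cyclodeca-1(10),4-dien-6-ol, configured at C2, C6, C7 and C8 as in 28 | C=C(CO[Si](CC)(CC)CC)[C@@H]1[C@@H](O[Si](CC)(CC)CC)C/C(C)=C/[C@@H](O[Si](C)(C)C(C)(C)C)C/C(C)=C\[C@H]1O
A3 | alternative 2 | 1-[(E)-2-(dimethylphenylsilyl)ethenyl]-5-[(4-methoxybenzyl)oxy]-3-methyl-6-(prop-1-en-2-yl)cyclohex-2-en-1-ol, ethenyl trans to propenyl, benzyloxy trans to propenyl | O[C@@]1(/C=C/[Si](C)(C)c2ccccc2)C=C(C)C[C@H](OCc2ccc(OC)cc2)[C@H]1C(C)=C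
A4 | alternative 2 | (1(10)E,4Z)-8-(dimethylphenylsilyl)-2-[(4-methoxybenzyl)oxy]-4,10-dimethylcyclodeca-1(10),4-dien-6-one (germacrane numbering) | O=C1C[C@@H]([Si](C)(C)c2ccccc2)C/C(C)=C/[C@@H](OCc2ccc(OC)cc2)C/C(C)=C\1
A5 | alternative 3 | cis-anti-cis 6-4-4 tricyclic ketone (central cyclobutane C5, C10, C1, C4; methyls on C4 and C10; OTBS on C2 and C8; CH2CO2Me on C7) | O=C1[C@H](CC(=O)OC)[C@@H](O[Si](C)(C)C(C)(C)C)C[C@]2(C)[C@H]1[C@@]1(C)C[C@H](O[Si](C)(C)C(C)(C)C)[C@H]12
A6 | alternative 3 | methyl 2-[(1(10)E,4Z)-2,8-bis(tert-butyldimethylsilyloxy)-4,10-dimethyl-6-oxocyclodeca-1(10),4-dien-7-yl]acetate (germacrane numbering) | O=C1[C@H](CC(=O)OC)[C@@H](O[Si](C)(C)C(C)(C)C)C/C(C)=C/[C@@H](O[Si](C)(C)C(C)(C)C)C/C(C)=C\1
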